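**Retrosynthetic overview**

1. Target 31 ⇐ 30 (fluoride removal of two TBS ethers and the TMSE ester) ⇐ 29 (hydroxyl-directed hydrogenation of C6=C7 of the 2-benzoxepine core sets C6).
2. 29 ⇐ cyclobutenol ester 21 + oxepinone 28: the lactone C=C (future C5a–C9a) is inserted into the C1–C2 bond of the cyclobutenol (ring expansion four → six), forming C5a–C6 and C9–C9a and the stereocentres C5a, C9 and C9a.
3. Enabling feature: carbinol C9 is β to the lactone carbonyl C1 (retro-aldol across C9–C9a), the isopropyl-bearing C6 sits on the lactone β-carbon C5a (retro-1,4-addition), and C6 and C9 are 1,4-related in the carbocycle. Joining C6 to C9 therefore gives a strained 2-isopropylcyclobut-2-en-1-ol that stores both the ketone and the alkenyl nucleophile.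
4. 21 ⇐ acid 14 + diol 19 (from 1,2-bis(trimethylsilyloxy)cyclobutene); 14 ⇐ catalytic asymmetric Diels–Alder of triene 9 with methyl vinyl ketone; 28 ⇐ Morita–Baylis–Hillman adduct 25 by acyl transposition and ring-closing metathesis.
5. Ring order: side-chain cyclohexene (step 6), oxepinone (step 17), core cyclohexene by expansion of the purchased four-membered ring (step 18).

Key step: step 18

Abbreviations: TBS = tert-butyl(dimethyl)silyl; TMS = trimethylsilyl; TMSE = 2-(trimethylsilyl)ethyl.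

Remark: 6, 7, 16–19, 25 and 26 are racemic and 21 is a 1:1 pair of carbinol epimers; each of these stereocentres is destroyed later (elimination, transposition or ring opening), so the route still leads to one enantiomer.

Remark: the catalyst antipodes in steps 6 and 18 are assigned from the accepted facial models of these catalyst classes; should the sense prove opposite, the mirror-image catalyst would be used.

**Route**

Step 1
Reactants: 1 2-bromoprop-2-en-1-ol
Product: 2 [(2-bromoprop-2-en-1-yl)oxy](tert-butyl)dimethylsilane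
Conditions: TBSCl, imidazole, CH2Cl2, 0 °C → rt
Reagents that add atoms: tert-butyl(chloro)dimethylsilane, CC(C)(C)[Si](C)(C)Cl
Why: Routine silylation of a primary alcohol gives the alkenyl bromide needed for the Heck coupling.

Step 2
Reactants: 3 methyl 3-hydroxypropanoate
Product: 4 methyl 3-(TBS-oxy)propanoate
Conditions: TBSCl, imidazole, CH2Cl2, 0 °C → rt
Reagents that add atoms: tert-butyl(chloro)dimethylsilane, CC(C)(C)[Si](C)(C)Cl
Why: Routine silylation of a primary alcohol.

Step 3
Reactants: 4 methyl 3-(TBS-oxy)propanoate; 5 acrolein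
Product: 6 methyl 2-[(TBS-oxy)methyl]-3-hydroxypent-4-enoate (racemic, both diastereomers)
Conditions: LDA, THF, −78 °C; then 5, −78 °C; aq. NH4Cl
Reagents that add atoms: none
Why: Aldol addition of the kinetic lithium ester enolate to acrolein (1,2-addition) at −78 °C should outpace β-elimination of the silyloxy group, and both new stereocentres are erased in step 4.

Step 4
Reactants: 6 methyl 2-[(TBS-oxy)methyl]-3-hydroxypent-4-enoate
Product: 8 methyl (2E)-2-[(TBS-oxy)methyl]penta-2,4-dienoate, via allylic mesylate 7 (not isolated)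
Conditions: MsCl, Et3N, CH2Cl2, 0 °C; then DBU, rt
Reagents that add atoms: none
Why: Mesylation and E1cB elimination should give the conjugated dienoate, the (2E) isomer with ester and vinyl trans being the less strained, tiglate-type product.

Step 5
Reactants: 8 methyl (2E)-2-[(TBS-oxy)methyl]penta-2,4-dienoate; 2 [(2-bromoprop-2-en-1-yl)oxy](tert-butyl)dimethylsilane
Product: 9 methyl (2E,4E)-2,6-bis[(TBS-oxy)methyl]hepta-2,4,6-trienoate
Conditions: Pd(OAc)2 (5 mol%), Bu4NCl, K2CO3, DMF, 60 °C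
Reagents that add atoms: none
Why: Mizoroki–Heck alkenylation at the terminal vinyl carbon of the dienoate (syn insertion, syn β-hydride elimination) should give the (4E) triene and leave the trisubstituted enoate geometry unchanged.

Step 6
Reactants: 9 methyl (2E,4E)-2,6-bis[(TBS-oxy)methyl]hepta-2,4,6-trienoate; 10 methyl vinyl ketone
Product: 11 methyl (2E)-3-{(1S,6S)-6-acetyl-3-[(TBS-oxy)methyl]cyclohex-2-en-1-yl}-2-[(TBS-oxy)methyl]prop-2-enoate
Conditions: (R)-α,α-diphenylprolinol-derived B-(o-tolyl)oxazaborolidine (20 mol%), Tf2NH (17 mol%), CH2Cl2, −78 → −40 °C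
Reagents that add atoms: none
Why: Catalytic enantioselective Diels–Alder reaction on the only diene unit that can become s-cis, in which the terminal chain (ortho) and the 2-substituent (para) both direct the acetyl group to C6, the endo transition state gives the cis C1/C6 pair, and the protonated oxazaborolidine shields one face of the boron-bound enone so that both centres arise in the (1S,6S) sense.

Step 7
Reactants: 11 methyl (2E)-3-{(1S,6S)-6-acetyl-3-[(TBS-oxy)methyl]cyclohex-2-en-1-yl}-2-[(TBS-oxy)methyl]prop-2-enoate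
Product: 12 methyl (2E)-2-[(TBS-oxy)methyl]-3-{(1S,6S)-3-[(TBS-oxy)methyl]-6-(prop-1-en-2-yl)cyclohex-2-en-1-yl}prop-2-enoate
Conditions: Zn, CH2Br2, TiCl4, THF/CH2Cl2, 0 °C → rt
Reagents that add atoms: dibromomethane, BrCBr
Why: Non-basic Lombardo-type methylenation converts the epimerisable methyl ketone into the isopropenyl group without loss of the cis configuration and leaves the ester untouched.

Step 8
Reactants: 12 methyl (2E)-2-[(TBS-oxy)methyl]-3-{(1S,6S)-3-[(TBS-oxy)methyl]-6-(prop-1-en-2-yl)cyclohex-2-en-1-yl}prop-2-enoate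
Product: 13 methyl (2E)-2-[(TBS-oxy)methyl]-3-{(1S,6R)-3-[(TBS-oxy)methyl]-6-(propan-2-yl)cyclohex-2-en-1-yl}prop-2-enoate
Conditions: H2 (1 atm), RhCl(PPh3)3 (5 mol%), benzene, rt
Reagents that add atoms: none
Why: Homogeneous hydrogenation with RhCl(PPh3)3 reduces the 1,1-disubstituted alkene far faster than the two trisubstituted alkenes; no stereocentre is formed (the descriptor at C6 changes only by priority).

Step 9
Reactants: 13 methyl (2E)-2-[(TBS-oxy)methyl]-3-{(1S,6R)-3-[(TBS-oxy)methyl]-6-(propan-2-yl)cyclohex-2-en-1-yl}prop-2-enoate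
Product: 14 (2E)-2-[(TBS-oxy)methyl]-3-{(1S,6R)-3-[(TBS-oxy)methyl]-6-(propan-2-yl)cyclohex-2-en-1-yl}prop-2-enoic acid
Conditions: LiOH, THF/MeOH/H2O, rt; then HCl to pH 4
Reagents that add atoms: lithium hydroxide, [Li+].[OH-]
Why: Saponification of the methyl ester is compatible with primary TBS ethers, and hydroxide is too weak a base to remove the doubly allylic C1–H.

Step 10
Reactants: 15 1,2-bis(trimethylsilyloxy)cyclobut-1-ene
Product: 16 2-(TMS-oxy)-2-[(TMS-oxy)methyl]cyclobutan-1-one (racemic)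
Conditions: monomeric formaldehyde (THF solution), TMSOTf (5 mol%), CH2Cl2, −78 °C; pyridine quench
Reagents that add atoms: formaldehyde, C=O
Why: Mukaiyama aldol addition of the acyloin bis-silyl enol ether to formaldehyde with silyl transfer uses the known reactivity of this enediol ether towards aldehydes; the stereocentre is erased in step 18.

Step 11
Reactants: 16 2-(TMS-oxy)-2-[(TMS-oxy)methyl]cyclobutan-1-one
Product: 17 4-(TMS-oxy)-4-[(TMS-oxy)methyl]cyclobut-1-en-1-yl trifluoromethanesulfonate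
Conditions: KHMDS, THF, −78 °C; then PhNTf2, −78 → 0 °C
Reagents that add atoms: N-phenylbis(trifluoromethanesulfonimide), O=S(=O)(N(c1ccccc1)S(=O)(=O)C(F)(F)F)C(F)(F)F
Why: The ketone has a single enolisable α-position, so enolate O-triflation can give only this cyclobutenyl triflate.

Step 12
Reactants: 17 4-(TMS-oxy)-4-[(TMS-oxy)methyl]cyclobut-1-en-1-yl trifluoromethanesulfonate
Product: 19 1-(hydroxymethyl)-2-(propan-2-yl)cyclobut-2-en-1-ol (racemic), via bis-silyl ether 18 (not isolated)
Conditions: iPrZnBr, Pd(OAc)2 (3 mol%), CPhos (6 mol%), THF, rt; then citric acid, MeOH, 0 °C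
Reagents that add atoms: isopropylzinc bromide, CC(C)[Zn]Br
Why: Negishi coupling of an alkenyl triflate with a secondary alkylzinc reagent, in which the biaryl phosphine suppresses isomerisation to the n-propyl product, is followed by mild acidic methanolysis of both TMS ethers.

Step 13
Reactants: 14 (2E)-2-[(TBS-oxy)methyl]-3-{(1S,6R)-3-[(TBS-oxy)methyl]-6-(propan-2-yl)cyclohex-2-en-1-yl}prop-2-enoic acid; 19 1-(hydroxymethyl)-2-(propan-2-yl)cyclobut-2-en-1-ol
Product: 21 [1-hydroxy-2-(propan-2-yl)cyclobut-2-en-1-yl]methyl (2E)-2-[(TBS-oxy)methyl]-3-{(1S,6R)-3-[(TBS-oxy)methyl]-6-(propan-2-yl)cyclohex-2-en-1-yl}prop-2-enoate (1:1 carbinol epimers), via mixed anhydride 20 (not isolated)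
Conditions: 2,4,6-trichlorobenzoyl chloride, Et3N, THF, rt; then 19, DMAP, toluene, rt
Reagents that add atoms: none
Why: Yamaguchi esterification acylates the primary hydroxyl selectively because the tertiary cyclobutenyl alcohol is too hindered.

Step 14
Reactants: 22 2-(trimethylsilyl)ethan-1-ol; 23 acryloyl chloride
Product: 24 2-(trimethylsilyl)ethyl prop-2-enoate
Conditions: Et3N, CH2Cl2, 0 °C
Reagents that add atoms: none
Why: Simple O-acylation of a primary alcohol with an acid chloride.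

Step 15
Reactants: 24 2-(trimethylsilyl)ethyl prop-2-enoate; 5 acrolein
Product: 25 TMSE 3-hydroxy-2-methylidenepent-4-enoate (racemic)
Conditions: DABCO (20 mol%), 1,4-dioxane/H2O, rt
Reagents that add atoms: none
Why: Morita–Baylis–Hillman reaction in which the ammonium enolate of the acrylate adds 1,2 to acrolein; the carbinol centre is erased in step 16.

Step 16
Reactants: 25 TMSE 3-hydroxy-2-methylidenepent-4-enoate; 23 acryloyl chloride
Product: 27 TMSE (2E)-2-[(prop-2-enoyloxy)methyl]penta-2,4-dienoate, via secondary acrylate 26 (not isolated)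
Conditions: 23, Et3N, DMAP (cat.), CH2Cl2, −20 °C; then DABCO (20 mol%), THF, 50 °C
Reagents that add atoms: none
Why: O-Acylation followed by DABCO-catalysed allylic transposition of the Morita–Baylis–Hillman ester (amine SN2′ addition, loss of carboxylate, return at the primary carbon) should equilibrate to the linearly conjugated (2E) dienoate with ester and vinyl trans.

Step 17
Reactants: 27 TMSE (2E)-2-[(prop-2-enoyloxy)methyl]penta-2,4-dienoate
Product: 28 TMSE 7-oxo-2,7-dihydrooxepine-3-carboxylate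
Conditions: second-generation Grubbs catalyst RuCl2(=CHPh)(H2IMes)(PCy3) (10 mol%), toluene (2 mM), 80 °C
Reagents that add atoms: none
Why: Ring-closing metathesis between the terminal vinyl group of the diene and the acrylate forms the cis enoate of the seven-membered lactone, the trisubstituted acrylate alkene being too hindered and electron-poor to take part.

Step 18
Reactants: 21 [1-hydroxy-2-(propan-2-yl)cyclobut-2-en-1-yl]methyl ester of 14; 28 TMSE 7-oxo-2,7-dihydrooxepine-3-carboxylate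
Product: 29 TMSE (5aS,9S,9aS)-9-hydroxy-1-oxo-6-(propan-2-yl)-9-({[(2E)-2-[(TBS-oxy)methyl]-3-{(1S,6R)-3-[(TBS-oxy)methyl]-6-(propan-2-yl)cyclohex-2-en-1-yl}prop-2-enoyl]oxy}methyl)-1,3,5a,8,9,9a-hexahydro-2-benzoxepine-4-carboxylate
Conditions: [Rh(OH)((S)-binap)]2 (5 mol%), toluene, 40 °C
Reagents that add atoms: none
Why: Proposed new method: the monovalent rhodium alkoxide of 21 should undergo strain-driven β-carbon elimination of the C(sp2)–C(carbinol) bond to a (Z)-alkenylrhodium ketone, which adds 1,4 to the cis-disubstituted enoate of 28 (bond C5a–C6), and the resulting rhodium enolate then closes onto the tethered ketone by aldol addition (bond C9–C9a) before alkoxide exchange with fresh 21 turns the catalyst over, so the four-membered ring is expanded by the two lactone carbons. The closest known reactions are the rhodium-catalysed insertion of alkynes and vinyl ketones into benzocyclobutenols, the Hayashi–Miyaura asymmetric 1,4-addition and rhodium-catalysed tandem conjugate addition–aldol cyclisations. The new cyclohexene ring closes by a 6-(enolexo)-exo-trig aldol. C5a is set by the (S)-binap ligand through enantioface selection in the carborhodation (by analogy with cyclic enones and lactones); C9 is set by a closed Zimmerman–Traxler-type transition state in which the ring-locked enolate geometry places the ketone oxygen anti to the C9a–C5a bond (equatorial OH, axial CH2O); C9a is set by closure anti to the C5 vinyl carbon (trans ring fusion) and stays epimerisable towards that more stable arrangement. The step needs cleavage of the alkenyl–carbinol bond and not the allylic sp3–sp3 bond (the site selectivity known for benzocyclobutenols) and attack on the lactone enoate and not on the two trisubstituted acrylates, which their substitution secures; both carbinol epimers of 21 converge because that centre is erased.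

Step 19
Reactants: 29 TMSE (5aS,9S,9aS)-hexahydro-2-benzoxepine ester described in step 18
Product: 30 TMSE (5aS,6R,9S,9aS)-9-hydroxy-1-oxo-6-(propan-2-yl)-9-({[(2E)-2-[(TBS-oxy)methyl]-3-{(1S,6R)-3-[(TBS-oxy)methyl]-6-(propan-2-yl)cyclohex-2-en-1-yl}prop-2-enoyl]oxy}methyl)-1,3,5a,6,7,8,9,9a-octahydro-2-benzoxepine-4-carboxylate
Conditions: H2 (50 atm), [Rh(nbd)(dppb)]BF4 (10 mol%), CH2Cl2, rt
Reagents that add atoms: none
Why: Hydroxyl-directed hydrogenation with a cationic rhodium diphosphine catalyst delivers hydrogen to C6=C7 from the face of the C9 hydroxyl, which is also the face not shielded by the axial C9 CH2O group, so the isopropyl group becomes equatorial and trans to C5 (6R) while the non-coordinating trisubstituted alkenes are not reduced.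

Step 20
Reactants: 30 TMSE (5aS,6R,9S,9aS)-octahydro-2-benzoxepine ester described in step 19
Product: 31 (5aS,6R,9S,9aS)-9-hydroxy-9-({[(2E)-2-(hydroxymethyl)-3-{(1S,6R)-3-(hydroxymethyl)-6-(propan-2-yl)cyclohex-2-en-1-yl}prop-2-enoyl]oxy}methyl)-1-oxo-6-(propan-2-yl)-1,3,5a,6,7,8,9,9a-octahydro-2-benzoxepine-4-carboxylic acid (CNP0361406.9)
Conditions: TASF (tris(dimethylamino)sulfonium difluorotrimethylsilicate), DMF, 0 °C → rt; aq. NH4Cl
Reagents that add atoms: none
Why: Fluoride-mediated desilylation cleaves both primary TBS ethers and the TMSE ester (β-elimination to ethene and fluorotrimethylsilane) in one mild, non-hydrolytic operation that leaves the lactone and the ester linkage intact.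

**Compound list**

1 | 2-bromoprop-2-en-1-ol | OCC(Br)=C | starting material
2 | [(2-bromoprop-2-en-1-yl)oxy](tert-butyl)dimethylsilane | C=C(Br)CO[Si](C)(C)C(C)(C)C | intermediate
3 | methyl 3-hydroxypropanoate | COC(=O)CCO | starting material
4 | methyl 3-(TBS-oxy)propanoate | COC(=O)CCO[Si](C)(C)C(C)(C)C | intermediate
5 | acrolein (prop-2-enal) | C=CC=O | starting material
6 | methyl 2-[(TBS-oxy)methyl]-3-hydroxypent-4-enoate (racemic diastereomers) | COC(=O)C(CO[Si](C)(C)C(C)(C)C)C(O)C=C | intermediate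
7 | methyl 2-[(TBS-oxy)methyl]-3-(methanesulfonyloxy)pent-4-enoate | COC(=O)C(CO[Si](C)(C)C(C)(C)C)C(OS(C)(=O)=O)C=C | intermediate
8 | methyl (2E)-2-[(TBS-oxy)methyl]penta-2,4-dienoate | C=C/C=C(\CO[Si](C)(C)C(C)(C)C)C(=O)OC | intermediate
9 | methyl (2E,4E)-2,6-bis[(TBS-oxy)methyl]hepta-2,4,6-trienoate | C=C(CO[Si](C)(C)C(C)(C)C)/C=C/C=C(\CO[Si](C)(C)C(C)(C)C)C(=O)OC | intermediate
10 | methyl vinyl ketone (but-3-en-2-one) | CC(=O)C=C | starting material
11 | methyl (2E)-3-{(1S,6S)-6-acetyl-3-[(TBS-oxy)methyl]cyclohex-2-en-1-yl}-2-[(TBS-oxy)methyl]prop-2-enoate | COC(=O)/C(=C/[C@@H]1C=C(CO[Si](C)(C)C(C)(C)C)CC[C@@H]1C(C)=O)CO[Si](C)(C)C(C)(C)C | intermediate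
12 | methyl (2E)-2-[(TBS-oxy)methyl]-3-{(1S,6S)-3-[(TBS-oxy)methyl]-6-(prop-1-en-2-yl)cyclohex-2-en-1-yl}prop-2-enoate | COC(=O)/C(=C/[C@@H]1C=C(CO[Si](C)(C)C(C)(C)C)CC[C@@H]1C(C)=C)CO[Si](C)(C)C(C)(C)C | intermediate
13 | methyl (2E)-2-[(TBS-oxy)methyl]-3-{(1S,6R)-3-[(TBS-oxy)methyl]-6-(propan-2-yl)cyclohex-2-en-1-yl}prop-2-enoate | COC(=O)/C(=C/[C@@H]1C=C(CO[Si](C)(C)C(C)(C)C)CC[C@@H]1C(C)C)CO[Si](C)(C)C(C)(C)C | intermediate
14 | (2E)-2-[(TBS-oxy)methyl]-3-{(1S,6R)-3-[(TBS-oxy)methyl]-6-(propan-2-yl)cyclohex-2-en-1-yl}prop-2-enoic acid | OC(=O)/C(=C/[C@@H]1C=C(CO[Si](C)(C)C(C)(C)C)CC[C@@H]1C(C)C)CO[Si](C)(C)C(C)(C)C | intermediate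
15 | 1,2-bis(trimethylsilyloxy)cyclobut-1-ene | C[Si](C)(C)OC1=C(O[Si](C)(C)C)CC1 | starting material
16 | 2-(TMS-oxy)-2-[(TMS-oxy)methyl]cyclobutan-1-one (racemic) | O=C1CCC1(CO[Si](C)(C)C)O[Si](C)(C)C | intermediate
17 | 4-(TMS-oxy)-4-[(TMS-oxy)methyl]cyclobut-1-en-1-yl trifluoromethanesulfonate (racemic) | O=S(=O)(OC1=CCC1(CO[Si](C)(C)C)O[Si](C)(C)C)C(F)(F)F | intermediate
18 | 2-(propan-2-yl)-1-(TMS-oxy)-1-[(TMS-oxy)methyl]cyclobut-2-ene (racemic) | CC(C)C1=CCC1(CO[Si](C)(C)C)O[Si](C)(C)C | intermediate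
19 | 1-(hydroxymethyl)-2-(propan-2-yl)cyclobut-2-en-1-ol (racemic) | CC(C)C1=CCC1(O)CO | intermediate
20 | mixed anhydride of acid 14 with 2,4,6-trichlorobenzoic acid | O=C(OC(=O)c1c(Cl)cc(Cl)cc1Cl)/C(=C/[C@@H]1C=C(CO[Si](C)(C)C(C)(C)C)CC[C@@H]1C(C)C)CO[Si](C)(C)C(C)(C)C | intermediate
21 | [1-hydroxy-2-(propan-2-yl)cyclobut-2-en-1-yl]methyl (2E)-2-[(TBS-oxy)methyl]-3-{(1S,6R)-3-[(TBS-oxy)methyl]-6-(propan-2-yl)cyclohex-2-en-1-yl}prop-2-enoate (1:1 carbinol epimers) | CC(C)C1=CCC1(O)COC(=O)/C(=C/[C@@H]2C=C(CO[Si](C)(C)C(C)(C)C)CC[C@@H]2C(C)C)CO[Si](C)(C)C(C)(C)C | intermediate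
22 | 2-(trimethylsilyl)ethan-1-ol | C[Si](C)(C)CCO | starting material
23 | acryloyl chloride (prop-2-enoyl chloride) | C=CC(=O)Cl | starting material
24 | 2-(trimethylsilyl)ethyl prop-2-enoate | C=CC(=O)OCC[Si](C)(C)C | intermediate
25 | TMSE 3-hydroxy-2-methylidenepent-4-enoate (racemic) | C=CC(O)C(=C)C(=O)OCC[Si](C)(C)C | intermediate
26 | TMSE 2-methylidene-3-(prop-2-enoyloxy)pent-4-enoate (racemic) | C=CC(OC(=O)C=C)C(=C)C(=O)OCC[Si](C)(C)C | intermediate
27 | TMSE (2E)-2-[(prop-2-enoyloxy)methyl]penta-2,4-dienoate | C=C/C=C(\COC(=O)C=C)C(=O)OCC[Si](C)(C)C | intermediate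
28 | TMSE 7-oxo-2,7-dihydrooxepine-3-carboxylate | O=C1C=CC=C(C(=O)OCC[Si](C)(C)C)CO1 | intermediate
29 | TMSE (5aS,9S,9aS)-9-hydroxy-1-oxo-6-(propan-2-yl)-9-({[(2E)-2-[(TBS-oxy)methyl]-3-{(1S,6R)-3-[(TBS-oxy)methyl]-6-(propan-2-yl)cyclohex-2-en-1-yl}prop-2-enoyl]oxy}methyl)-1,3,5a,8,9,9a-hexahydro-2-benzoxepine-4-carboxylate | CC(C)C1=CC[C@@](O)(COC(=O)/C(=C/[C@@H]2C=C(CO[Si](C)(C)C(C)(C)C)CC[C@@H]2C(C)C)CO[Si](C)(C)C(C)(C)C)[C@H]2C(=O)OCC(C(=O)OCC[Si](C)(C)C)=C[C@H]12 | intermediate
30 | TMSE (5aS,6R,9S,9aS)-9-hydroxy-1-oxo-6-(propan-2-yl)-9-({[(2E)-2-[(TBS-oxy)methyl]-3-{(1S,6R)-3-[(TBS-oxy)methyl]-6-(propan-2-yl)cyclohex-2-en-1-yl}prop-2-enoyl]oxy}methyl)-1,3,5a,6,7,8,9,9a-octahydro-2-benzoxepine-4-carboxylate | CC(C)[C@H]1CC[C@@](O)(COC(=O)/C(=C/[C@@H]2C=C(CO[Si](C)(C)C(C)(C)C)CC[C@@H]2C(C)C)CO[Si](C)(C)C(C)(C)C)[C@H]2C(=O)OCC(C(=O)OCC[Si](C)(C)C)=C[C@H]12 | intermediate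
31 | (5aS,6R,9S,9aS)-9-hydroxy-9-({[(2E)-2-(hydroxymethyl)-3-{(1S,6R)-3-(hydroxymethyl)-6-(propan-2-yl)cyclohex-2-en-1-yl}prop-2-enoyl]oxy}methyl)-1-oxo-6-(propan-2-yl)-1,3,5a,6,7,8,9,9a-octahydro-2-benzoxepine-4-carboxylic acid | CC(C)[C@H]1CC[C@@](O)(COC(=O)/C(=C/[C@@H]2C=C(CO)CC[C@@H]2C(C)C)CO)[C@H]2C(=O)OCC(C(=O)O)=C[C@H]12 | target

**Totals**

Total step count: 20.
Longest linear sequence: 12 steps (steps 2–9, 13, 18, 19, 20).

**Steps most likely to fail and fallbacks**

Step 18. The alkenylrhodium or the rhodium enolate may be protonated before the next C–C bond forms, the cyclobutenol may open electrocyclically instead of by β-carbon elimination, and a reversible aldol closure could erode the C9 configuration. The fallback uses known reactions, sets out from lactone 28 and acid 14 and comes back at 29. Hayashi–Miyaura asymmetric 1,4-addition of commercial 4,4,5,5-tetramethyl-2-(3-methylbut-1-en-2-yl)-1,3,2-dioxaborolane to 28 ([Rh(OH)((S)-binap)]2, dioxane/H2O) gives TMSE (5R)-5-(3-methylbut-1-en-2-yl)-7-oxo-2,5,6,7-tetrahydrooxepine-3-carboxylate F1. Alkylation of the caesium salt of 14 (Cs2CO3, DMF) with the known α-bromo ketone 1-bromopent-4-en-2-one gives the 2-oxopent-4-en-1-yl ester of 14 F2. Aldol addition of the lithium enolate of F1 (LiHMDS, THF, −78 °C) to the ketone of F2, anti to the alkenyl group, gives the seco-diene aldol adduct F3, whose carbinol epimers would be separated. Ring-closing metathesis of the two terminal alkenes of F3 (second-generation Grubbs catalyst RuCl2(=CHPh)(H2IMes)(PCy3), CH2Cl2, 40 °C) then forms the C6=C7 bond and returns 29.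

Step 17. Ring closure may stall because ruthenium is held as a stabilised conjugated vinyl carbene, and intermolecular oligomerisation may win over formation of the conjugated seven-membered diene. The fallback sets out from acrylate 24 and comes back at 28 without metathesis. Morita–Baylis–Hillman reaction of 24 with aqueous formaldehyde (DABCO, dioxane/H2O) gives TMSE 2-(hydroxymethyl)prop-2-enoate F4. Esterification with commercial (2Z)-3-iodoprop-2-enoic acid (EDC·HCl, DMAP, CH2Cl2, 0 °C) gives TMSE 2-({[(2Z)-3-iodoprop-2-enoyl]oxy}methyl)prop-2-enoate F5. An intramolecular Mizoroki–Heck reaction of F5 (Pd(OAc)2, PPh3, Ag2CO3, MeCN, 60 °C) closes the ring in the 7-endo mode at the acrylate terminus and β-hydride elimination gives 28.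

Step 6. Facial or endo selectivity may be poor, and the Lewis-basic silyl ethers and ester may deactivate the cationic boron catalyst. The fallback replaces catalyst control by auxiliary control, sets out from triene 9 and comes back at 11. Diels–Alder reaction of 9 with (4R)-4-benzyl-3-(prop-2-enoyl)-1,3-oxazolidin-2-one (Et2AlCl, CH2Cl2, −78 °C; chelated s-cis imide, diene approach anti to the benzyl group) gives the cis imide adduct F6. Treatment with MeNH(OMe)·HCl and AlMe3 gives the Weinreb amide F7. Addition of MeMgBr (THF, −78 → 0 °C) then gives methyl ketone 11.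

Further compounds
F1 | step 18 | TMSE (5R)-5-(3-methylbut-1-en-2-yl)-7-oxo-2,5,6,7-tetrahydrooxepine-3-carboxylate | CC(C)C(=C)[C@@H]1CC(=O)OCC(C(=O)OCC[Si](C)(C)C)=C1
F2 | step 18 | 2-oxopent-4-en-1-yl (2E)-2-[(TBS-oxy)methyl]-3-{(1S,6R)-3-[(TBS-oxy)methyl]-6-(propan-2-yl)cyclohex-2-en-1-yl}prop-2-enoate | C=CCC(=O)COC(=O)/C(=C/[C@@H]1C=C(CO[Si](C)(C)C(C)(C)C)CC[C@@H]1C(C)C)CO[Si](C)(C)C(C)(C)C
F3 | step 18 | seco-diene aldol adduct of F1 and F2, configured as 29 (6-[2-hydroxy-1-(acyloxy)pent-4-en-2-yl]-5-(3-methylbut-1-en-2-yl) oxepinone ester) | C=CC[C@@](O)(COC(=O)/C(=C/[C@@H]2C=C(CO[Si](C)(C)C(C)(C)C)CC[C@@H]2C(C)C)CO[Si](C)(C)C(C)(C)C)[C@H]1C(=O)OCC(C(=O)OCC[Si](C)(C)C)=C[C@@H]1C(=C)C(C)C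
F4 | step 17 | TMSE 2-(hydroxymethyl)prop-2-enoate | C=C(CO)C(=O)OCC[Si](C)(C)C
F5 | step 17 | TMSE 2-({[(2Z)-3-iodoprop-2-enoyl]oxy}methyl)prop-2-enoate | C=C(COC(=O)/C=C\I)C(=O)OCC[Si](C)(C)C
F6 | step 6 | methyl (2E)-3-{(1S,6S)-6-{[(4R)-4-benzyl-2-oxo-1,3-oxazolidin-3-yl]carbonyl}-3-[(TBS-oxy)methyl]cyclohex-2-en-1-yl}-2-[(TBS-oxy)methyl]prop-2-enoate | COC(=O)/C(=C/[C@@H]1C=C(CO[Si](C)(C)C(C)(C)C)CC[C@@H]1C(=O)N1[C@H](Cc2ccccc2)COC1=O)CO[Si](C)(C)C(C)(C)C
F7 | step 6 | methyl (2E)-2-[(TBS-oxy)methyl]-3-{(1S,6S)-3-[(TBS-oxy)methyl]-6-[methoxy(methyl)carbamoyl]cyclohex-2-en-1-yl}prop-2-enoate | COC(=O)/C(=C/[C@@H]1C=C(CO[Si](C)(C)C(C)(C)C)CC[C@@H]1C(=O)N(C)OC)CO[Si](C)(C)C(C)(C)C
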